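## Analysis of the target

The target 13 is a 1H-indole, a benzene ring fused through C3a and C7a to a pyrrole ring. It carries bromine at C2, a methylsulfanyl group at C3 and bromine at C4 and C6, while N1, C5 and C7 carry hydrogen. It has no stereocentre and is achiral; the one stereocentre that appears on the way (C2 of an indoline) is carried as a racemate and vanishes on aromatization. The sensitive groups are the thioether (oxidation or halogenation at sulfur), the 2-bromoindole unit (unstable to acid and light) and three aryl C–Br bonds, which restrict organolithium, Grignard, low-valent transition-metal and dissolving-metal reagents to the one place where a bromine is meant to be exchanged. The difficulty is the halogen pattern: electrophilic bromination of an indole goes to C3 and C2 and then to C5 or C6, not cleanly to C4 and C6, so these two bromines must be on the benzene ring before the pyrrole ring is built, and the ring construction must leave them alone. In addition, C3 is crowded by the peri bromine at C4, and C2 needs a halogen placed without touching sulfur or the benzene ring. The feature used here is that the two bonds joining the pyrrole atoms to the benzene ring, N1–C7a and C3–C3a, end on neighbouring ring carbons, and that the C4 bromine sits on the carbon next to C3a. If C3a and C7a are the two carbons of an aryne, that bromine is its ortho substituent and decides which end takes nitrogen and which takes carbon.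

## Retrosynthetic reasoning

**C2–Br (13 to 12).** The last bond formed is C2–Br, and it is traced back to the carboxyl group of acid 12. A C2 carboxyl comes with the ring construction at no cost, it blocks C2 while sulfur is introduced at C3, and it marks the exact carbon where halogen must enter. The forward reaction has to be an ipso substitution: an electrophilic bromine source attacks C2, the C3 sulfur stabilizes the cation, and decarboxylation restores the indole. A direct C–H bromination was not chosen as the main line because it would first require a separate removal of the carboxyl group.

**C3–S (12 to 11 to 10).** Acid 12 comes from methyl ester 11 by hydrolysis, and the C3–S bond of 11 is cut to give indole ester 10. C3 is the inherently nucleophilic carbon of an indole, and in 10 it is the only free position of the pyrrole ring, so a sulfenyl cation donor can go nowhere else. The forward reaction must overcome the deactivation by the ester and the crowding by the C4 bromine, which favours a small, strongly electrophilic sulfur reagent.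

**Oxidation level and nitrogen protection (10 to 9 to 8).** Indole 10 is taken back to indoline 9 and then to its N-carbamate 8. This gives up no skeletal bond; it only recognizes that the ring-forming event delivers a 2,3-dihydroindole with a carbamate on nitrogen. Forward, acid removes the carbamate and a quinone oxidant removes two hydrogens, both routine on this ring system.

**N1–C7a and C3–C3a (8 to 7 plus 6, 7 from 5).** This is the disconnection that carries the plan. Both bonds from the benzene ring to the five-membered ring are cut at once, which leaves aryne 7 and the dehydroalanine carbamate 6 as a three-atom N–C–C partner. Cutting here, and not at N1–C2 or C2–C3, means that the benzene ring with both bromines is bought ready-made and the pyrrole ring is formed in one operation under conditions that do not touch aryl bromides. The forward reaction must place nitrogen on the aryne carbon remote from bromine and carbon on the one next to it. The ortho bromine provides exactly this bias. The aryne 7 is released from silyl triflate 5 by fluoride.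

**C–Si and O–S (5 to 4 to 3 to 2 to 1).** Triflate 5 is taken back to phenoxide 4, which arises from aryllithium 3 by migration of silicon from oxygen to carbon, and 3 comes from silyl ether 2 by exchange of one ortho bromine. Ether 2 is the O-silyl derivative of phenol 1. Phenol 1 is symmetric, so either ortho bromine gives the same product, and the bromine that is sacrificed is the one the target does not need. No C–C bond is made before the key step.

## Alternatives that were turned down

**Alternative 1:** Here the benzene ring is the ring that is built, by cutting C5–C6. The precursor is the pyrrole triene A2, 3-(1-bromoethenyl)-2-(2,2-dibromoethenyl)-1-tosylpyrrole. On heating it would undergo a disrotatory 6π electrocyclization, and loss of H and Br across the new C5–C6 bond would give 4,6-dibromo-1-tosylindole A1.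
- For it: each bromine of A1 is placed by construction, so there is no orientation question of the kind an unsymmetrical aryne raises. A1 is already aromatic and carries no ester to remove. On these two points it is stronger than the chosen plan.
- Against it: A2 needs a pyrrole with two different unsaturated arms on C2 and C3, a pattern that electrophilic substitution of a 2-acylpyrrole does not deliver, since that goes to C4. Each arm then has to be elaborated separately. The central double bond of the triene belongs to the aromatic pyrrole, and one terminus is fully substituted with a bromine pointing inward; both raise the barrier to closure. The 1-bromoethenyl arm can lose H and Br to an alkyne at the temperatures needed.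
- Comparison: from A1, detosylation, sulfenylation at C3 and bromination at C2 would still be needed to reach 13, so the count would exceed that of the chosen route. The chosen plan offers a precursor made in two steps and a ring closure of a known type on an intact benzene ring.

**Alternative 2:** This cuts C2–C3. The precursor is the isocyanide A4, 1,5-dibromo-3-isocyano-2-[(methylsulfanyl)methyl]benzene. A hindered lithium dialkylamide would deprotonate the sulfur-bearing benzylic carbon, the carbanion would add to the isocyanide carbon, and tautomerization would give 4,6-dibromo-3-(methylsulfanyl)-1H-indole A3.
- For it: sulfur is on C3 from the start, so no substitution at the crowded C3 is needed, and A3 is one C2 bromination away from 13. In the endgame it is clearly shorter than the chosen plan, one step against five.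
- Against it: A4 has an aryl hydrogen flanked by two bromines (the future C5–H), which is the kind of site a lithium amide deprotonates readily. That would start halogen migration or elimination to an aryne, in competition with the benzylic deprotonation. A4 itself requires a 2-methylaniline with the right bromines, benzylic bromination, thiolate substitution, formylation and dehydration, and the isocyanide is labile.
- Comparison: what is saved after the ring closure is spent before it, and the key step has a structural liability. The chosen plan forms the ring with fluoride at room temperature, conditions to which the C–Br bonds and the acidic aryl hydrogen are indifferent.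

**Alternative 3:** This cuts N1–C2 and C3–S together. The precursor is the bromoalkyne A6, N-[3,5-dibromo-2-(bromoethynyl)phenyl]-4-methylbenzenesulfonamide. The sulfonium salt A7, dimethyl(methylsulfanyl)sulfonium tetrafluoroborate, would transfer MeS+ to the aryl-bound alkyne carbon while the sulfonamide nitrogen attacks the bromine-bearing carbon in a 5-endo-dig closure. The product would be 2,4,6-tribromo-3-(methylsulfanyl)-1-tosylindole A5.
- For it: all four substituents of 13 are in place after the ring closure and only N-detosylation remains. It is the most convergent of the four plans and avoids both the substitution at the hindered C3 and any decarboxylation. On step economy after the key step it beats the chosen plan.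
- Against it: a bromoalkyne is a poor π-nucleophile and here it is flanked by an ortho bromine, and the sulfonamide nitrogen is a weak nucleophile, so the thiirenium pathway is slow and open to diversion. A6 needs an alkynylation that must distinguish one halogen among several on the same ring, followed by alkyne bromination, and it can cyclize prematurely under base. The final detosylation exposes a 2-bromo-N-sulfonylindole to nucleophiles.
- Comparison: the chosen plan gives up this economy. In return it has a ring-forming reaction of an established type, no cross-coupling on a polybrominated arene, and a carboxyl group that fixes the position of the last bromine.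

Key step: step 3

Remark on the chemistry: 6 (N-Boc-dehydroalanine methyl ester) is taken as a purchasable compound, and all indoline intermediates are racemic because the target is achiral.

## Route

Step 1
Reactants: 1 2,4,6-tribromophenol
Product: 2 (2,4,6-tribromophenoxy)trimethylsilane
Conditions: HMDS (0.7 equiv), THF, reflux; volatiles removed in vacuo, crude product used directly
Reagents that add atoms: hexamethyldisilazane, C[Si](C)(C)N[Si](C)(C)C
Why: O-silylation of an acidic phenol by a silazane; the three bromines make the phenol acidic enough to react without a catalyst, and ammonia is the only by-product, so the moisture-sensitive ether can be taken on after evaporation.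

Step 2
Reactants: 2 (2,4,6-tribromophenoxy)trimethylsilane
Product: 5 2,4-dibromo-6-(trimethylsilyl)phenyl trifluoromethanesulfonate, via aryllithium 3 (not isolated), via lithium phenoxide 4 (not isolated)
Conditions: n-BuLi (1.05 equiv), THF, −100 °C to −80 °C; then Tf2O (1.2 equiv), −100 °C to rt
Reagents that add atoms: trifluoromethanesulfonic anhydride, O=S(=O)(OS(=O)(=O)C(F)(F)F)C(F)(F)F
Why: Bromine–lithium exchange at one of the two equivalent bromines ortho to the silyloxy group gives 3, which undergoes an anionic 1,3 oxygen-to-carbon silyl shift (retro-Brook rearrangement) to phenoxide 4, and 4 is triflated on oxygen in the same flask. Lithium that ends up para should return to the ortho site by reversible exchange and is then consumed irreversibly by the silyl shift; 3 has no halogen next to lithium, so it cannot collapse to an aryne.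

Step 3
Reactants: 5 2,4-dibromo-6-(trimethylsilyl)phenyl trifluoromethanesulfonate; 6 methyl 2-[(tert-butoxycarbonyl)amino]acrylate
Product: 8 racemic 1-tert-butyl 2-methyl 4,6-dibromoindoline-1,2-dicarboxylate, via 3,5-dibromobenzyne 7 (not isolated)
Conditions: Bu4N[Ph3SiF2] (1.5 equiv), 6 (1.5 equiv), THF, rt, 5 added slowly over 1 h
Reagents that add atoms: none
Why: Fluoride from the silicate attacks the trimethylsilyl group of 5 and the ortho triflate leaves, releasing aryne 7 between the former C–Si and C–O carbons. The bromine next to the triple bond withdraws electron density and distorts the aryne, so the remote carbon is the more electrophilic end; the carbamate nitrogen of 6 adds there (future C7a) and the aryl anion develops at the carbon flanked by bromine (future C3a), where the C–Br bond stabilizes it. This anion closes onto the CH2 terminus of the acrylate in a 5-endo-trig conjugate addition, forming C3–C3a and the five-membered ring, and the ester enolate takes up the proton that was on nitrogen. The closest known reaction type is the fluoride-induced annulation of arynes with N-carbamoyl dehydroalanine esters to indoline-2-carboxylates, together with the distal-selective addition of nucleophiles to 3-haloarynes. The single new stereocentre, C2, arises from unselective protonation of the enolate, so 8 is racemic, which does not matter because step 5 removes the centre. The selectivity needed is the orientation of addition: the ortho bromine directs nitrogen to the remote carbon and gives the 4,6-dibromo pattern, while the second bromine, para to the future C3a, exerts only a weak opposing inductive bias. Ring closure has to outrun bromide loss and proton transfer at the aryl anion, which is helped by the acceptor being held three atoms away and by slow release of 7 into an excess of 6.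

Step 4
Reactants: 8 racemic 1-tert-butyl 2-methyl 4,6-dibromoindoline-1,2-dicarboxylate
Product: 9 racemic methyl 4,6-dibromoindoline-2-carboxylate
Conditions: TFA, CH2Cl2, 0 °C to rt; aq NaHCO3 work-up
Reagents that add atoms: none
Why: Acidolysis of a tert-butyl carbamate: protonation, loss of the tert-butyl cation as isobutene and decarboxylation of the carbamic acid. The methyl ester and the aryl bromides are inert to TFA, and the free N–H is needed so that the nitrogen lone pair can assist the dehydrogenation that follows.

Step 5
Reactants: 9 racemic methyl 4,6-dibromoindoline-2-carboxylate
Product: 10 methyl 4,6-dibromo-1H-indole-2-carboxylate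
Conditions: DDQ (1.1 equiv), toluene, rt to 60 °C
Reagents that add atoms: none
Why: Dehydrogenation of an indoline by a high-potential quinone: hydride is abstracted from C2 with help of the nitrogen lone pair and a proton is lost from C3, driven by the gain of pyrrole aromaticity. The C2 stereocentre disappears here, and the oxidant is used before sulfur is introduced.

Step 6
Reactants: 10 methyl 4,6-dibromo-1H-indole-2-carboxylate
Product: 11 methyl 4,6-dibromo-3-(methylsulfanyl)-1H-indole-2-carboxylate
Conditions: MeSSMe (0.65 equiv), SO2Cl2 (0.6 equiv), CH2Cl2, −20 °C; then 10, −20 °C to rt
Reagents that add atoms: methanesulfenyl chloride, CSCl, made in the flask from dimethyl disulfide, CSSC, and sulfuryl chloride, O=S(=O)(Cl)Cl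
Why: Electrophilic aromatic substitution (sulfenylation) at C3, the only free position of the pyrrole ring and its most nucleophilic carbon; the C2 ester blocks the other site, and the small sulfenyl electrophile should tolerate the peri C4 bromine, as other electrophiles do on 4,6-dihaloindole-2-carboxylates. Any N-sulfenylated material should revert to the C3 product under the HCl that forms.

Step 7
Reactants: 11 methyl 4,6-dibromo-3-(methylsulfanyl)-1H-indole-2-carboxylate
Product: 12 4,6-dibromo-3-(methylsulfanyl)-1H-indole-2-carboxylic acid
Conditions: LiOH·H2O (3 equiv), THF/MeOH/H2O, rt to 40 °C; then 1 M HCl to pH 3, 0 °C
Reagents that add atoms: lithium hydroxide, [Li+].[OH-]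
Why: Saponification of a methyl ester by acyl addition–elimination, then acidification in the cold; the thioether and the aryl bromides are untouched, and strongly acidic heating, which could move the sulfenyl group, is avoided.

Step 8
Reactants: 12 4,6-dibromo-3-(methylsulfanyl)-1H-indole-2-carboxylic acid
Product: 13 2,4,6-tribromo-3-(methylsulfanyl)-1H-indole
Conditions: NBS (1.05 equiv), LiOAc (0.1 equiv), dry DMF, 0 °C to rt, dark
Reagents that add atoms: N-bromosuccinimide, O=C1CCC(=O)N1Br
Why: Ipso-bromodecarboxylation, a Hunsdiecker-type halodecarboxylation of an electron-rich heteroaromatic acid: electrophilic bromine adds to C2, the cation at C3 is stabilized as a thionium ion by the methylsulfanyl group, and loss of CO2 from the carboxylate restores the indole. C3 is blocked and the benzene ring is deactivated by two bromines, so C2 is the only site open to substitution; dry conditions and one equivalent of NBS should keep sulfur at the sulfide level.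

## Compound list

1 | 2,4,6-tribromophenol | Oc1c(Br)cc(Br)cc1Br | starting material
2 | (2,4,6-tribromophenoxy)trimethylsilane | C[Si](C)(C)Oc1c(Br)cc(Br)cc1Br | intermediate
3 | (2,4-dibromo-6-lithiophenoxy)trimethylsilane | [Li]c1cc(Br)cc(Br)c1O[Si](C)(C)C | intermediate (not isolated)
4 | lithium 2,4-dibromo-6-(trimethylsilyl)phenoxide | [Li+].[O-]c1c(Br)cc(Br)cc1[Si](C)(C)C | intermediate (not isolated)
5 | 2,4-dibromo-6-(trimethylsilyl)phenyl trifluoromethanesulfonate | C[Si](C)(C)c1cc(Br)cc(Br)c1OS(=O)(=O)C(F)(F)F | intermediate
6 | methyl 2-[(tert-butoxycarbonyl)amino]acrylate | C=C(NC(=O)OC(C)(C)C)C(=O)OC | starting material
7 | 3,5-dibromobenzyne (3,5-dibromo-1,2-didehydrobenzene) | C1#CC(Br)=CC(Br)=C1 | intermediate (not isolated)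
8 | racemic 1-tert-butyl 2-methyl 4,6-dibromoindoline-1,2-dicarboxylate | COC(=O)C1Cc2c(Br)cc(Br)cc2N1C(=O)OC(C)(C)C | intermediate
9 | racemic methyl 4,6-dibromoindoline-2-carboxylate | COC(=O)C1Cc2c(Br)cc(Br)cc2N1 | intermediate
10 | methyl 4,6-dibromo-1H-indole-2-carboxylate | COC(=O)c1cc2c(Br)cc(Br)cc2[nH]1 | intermediate
11 | methyl 4,6-dibromo-3-(methylsulfanyl)-1H-indole-2-carboxylate | COC(=O)c1[nH]c2cc(Br)cc(Br)c2c1SC | intermediate
12 | 4,6-dibromo-3-(methylsulfanyl)-1H-indole-2-carboxylic acid | CSc1c(C(=O)O)[nH]c2cc(Br)cc(Br)c12 | intermediate
13 | 2,4,6-tribromo-3-(methylsulfanyl)-1H-indole | CSc1c(Br)[nH]c2cc(Br)cc(Br)c12 | target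

## Step count and risks

Total step count: 8. Longest linear sequence: 8 steps, from 1 to 13; 6 enters at step 3 as a purchased compound.

**Step 3 (key step).** Three processes can divert it.
- Erosion of the orientation of nitrogen addition: bromine distorts an aryne less than fluorine or an alkoxy group does, and the second bromine pulls weakly the other way.
- Proton transfer to the ortho-bromoaryl anion before it closes, which would stop at simple N-arylation.
- Loss of bromide from that anion to a new aryne, followed by oligomerization.

Fallback: it sets out from 6 and comes back to the route at 10. Compound 6 is used as a masked α-keto ester and heated in methanol with the hydrochloride of (3,5-dibromophenyl)hydrazine F1. Under acid the enamide reacts at its α-carbon through the N-acyliminium tautomer, not as a Michael acceptor; the Boc-amine fragment is lost and the hydrazone methyl 2-[2-(3,5-dibromophenyl)hydrazinylidene]propanoate F2 forms. Heating F2 in polyphosphoric acid should bring about Fischer indolization. Both ortho positions of the 3,5-dibromophenyl ring are equivalent, so only the 4,6-dibromo isomer 10 can form. This gives up the aryne logic and makes steps 1, 2, 4 and 5 unnecessary.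

**Step 2.** The most likely failure is scrambling of lithium among the bromine positions (exchange at the para bromine, or double exchange) before the silyl shift is complete. Incomplete O-triflation of the doubly ortho-substituted phenoxide is the second possibility.

Fallback: it sets out from 1 and comes back at 5.
- Phenol 1 is converted with MOMCl and i-Pr2NEt into 1,3,5-tribromo-2-(methoxymethoxy)benzene F3.
- The two ether oxygens chelate lithium and direct n-BuLi to an ortho bromine at −78 °C, and a Me3SiCl quench gives [3,5-dibromo-2-(methoxymethoxy)phenyl]trimethylsilane F4.
- HCl in methanol at rt removes the acetal and gives 2,4-dibromo-6-(trimethylsilyl)phenol F5; the silyl group on this electron-poor ring should resist protodesilylation.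
- The isolated, purified phenol is triflated with Tf2O and pyridine to give 5.

Silicon is thus introduced by intermolecular trapping instead of migration, and the triflation is done under amine-base conditions.

**Step 6.** The risk is slow substitution at a C3 that is deactivated by the ester and flanked by the C4 bromine. That would leave time for N-sulfenylation or for ring chlorination by residual chlorinating agent.

Fallback: it sets out from 10 and comes back at 13.
- Ester 10 is saponified with LiOH to 4,6-dibromo-1H-indole-2-carboxylic acid F6.
- Protodecarboxylation (Ag2CO3 catalytic, AcOH, DMSO, 120 °C) gives 4,6-dibromo-1H-indole F7, whose C3 is no longer deactivated by an ester.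
- Sulfenylation of F7 with MeSCl at low temperature gives 4,6-dibromo-3-(methylsulfanyl)-1H-indole F8.
- NBS (1 equiv, THF, −78 °C to 0 °C) brominates the one remaining pyrrole position, C2, giving 13.

The carboxyl group is then no longer the handle for the C2 bromine.

**Step 8.** The risk is that electrophilic bromine is consumed at sulfur (bromosulfonium formation and oxidation to the sulfoxide on work-up), or that ipso attack is too slow and substitution on the benzene ring competes.

Fallback: it sets out from 12 and comes back at 13. Acid 12 is protodecarboxylated (Ag2CO3 catalytic, AcOH, DMSO, 120 °C, or plain thermolysis in quinoline at about 200 °C if the thioether retards the silver catalyst) to 4,6-dibromo-3-(methylsulfanyl)-1H-indole F9, the same structure as F8. F9 is then brominated at its free C2–H with one equivalent of NBS at low temperature. This separates C–C cleavage from C–Br formation, and C–H substitution at C2 of a 3-sulfanylindole should be faster than the ipso process.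

## Further compounds

F1 | step 3 | (3,5-dibromophenyl)hydrazine | NNc1cc(Br)cc(Br)c1
F2 | step 3 | methyl 2-[2-(3,5-dibromophenyl)hydrazinylidene]propanoate | COC(=O)C(C)=NNc1cc(Br)cc(Br)c1
F3 | step 2 | 1,3,5-tribromo-2-(methoxymethoxy)benzene | COCOc1c(Br)cc(Br)cc1Br
F4 | step 2 | [3,5-dibromo-2-(methoxymethoxy)phenyl]trimethylsilane | COCOc1c(Br)cc(Br)cc1[Si](C)(C)C
F5 | step 2 | 2,4-dibromo-6-(trimethylsilyl)phenol | C[Si](C)(C)c1cc(Br)cc(Br)c1O
F6 | step 6 | 4,6-dibromo-1H-indole-2-carboxylic acid | OC(=O)c1cc2c(Br)cc(Br)cc2[nH]1
F7 | step 6 | 4,6-dibromo-1H-indole | Brc1cc(Br)c2cc[nH]c2c1
F8 | step 6 | 4,6-dibromo-3-(methylsulfanyl)-1H-indole | CSc1c[nH]c2cc(Br)cc(Br)c12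
F9 | step 8 | 4,6-dibromo-3-(methylsulfanyl)-1H-indole | CSc1c[nH]c2cc(Br)cc(Br)c12
A1 | alternative 1 | 4,6-dibromo-1-(4-methylbenzenesulfonyl)-1H-indole | Cc1ccc(cc1)S(=O)(=O)n1ccc2c(Br)cc(Br)cc21
A2 | alternative 1 | 3-(1-bromoethenyl)-2-(2,2-dibromoethenyl)-1-(4-methylbenzenesulfonyl)-1H-pyrrole | Cc1ccc(cc1)S(=O)(=O)n1ccc(C(Br)=C)c1C=C(Br)Br
A3 | alternative 2 | 4,6-dibromo-3-(methylsulfanyl)-1H-indole | CSc1c[nH]c2cc(Br)cc(Br)c12
A4 | alternative 2 | 1,5-dibromo-3-isocyano-2-[(methylsulfanyl)methyl]benzene | [C-]#[N+]c1cc(Br)cc(Br)c1CSC
A5 | alternative 3 | 2,4,6-tribromo-3-(methylsulfanyl)-1-(4-methylbenzenesulfonyl)-1H-indole | CSc1c(Br)n(S(=O)(=O)c2ccc(C)cc2)c2cc(Br)cc(Br)c12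
A6 | alternative 3 | N-[3,5-dibromo-2-(bromoethynyl)phenyl]-4-methylbenzenesulfonamide | Cc1ccc(cc1)S(=O)(=O)Nc1cc(Br)cc(Br)c1C#CBr
A7 | alternative 3 | dimethyl(methylsulfanyl)sulfonium tetrafluoroborate | CS[S+](C)C.F[B-](F)(F)F
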